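Numbering: C1 = C(OH) bearing C7H2OAc, C2 = CHOAc, C3=C4, C5 = allylic CHOBz, C6 = CHOBz next to C1. The target is (1R,2S,5R,6S). The β face carries O-2, O-5 and C7; the α face carries 1-OH and O-6.
Enabling feature: O-2 and O-5 are cis-1,4 on one face of the cyclohexene ring, and 1-OH and O-6 are cis on the other face. The ring is therefore an anti-dihydroxylated cyclohexa-1,4-diene with a local mirror plane through the midpoints of C3=C4 and C1–C6, and one silicon atom can span O-2 and O-5.
Retrosynthesis: the esters come off and the C1/C6 diol goes back to a C1=C6 alkene. C3=C4 and C1=C6 are then cut together by metathesis. This leaves two penta-1,4-dien-3-ol halves on an iPr2Si tether: C7/C1–C3 as a Baylis–Hillman acrylate and C4–C6 as divinylcarbinol.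
Forward: Baylis–Hillman adduct, resolution, mixed silaketal, double ring-closing metathesis (seven-membered silaketal ring first, then the carbocycle across it), ester reduction, directed dihydroxylation, silylene shift from O-5 to O-7, dibenzoylation, desilylation, diacetylation.
Stereochemistry: C2 comes from the lipase resolution. C5 comes from C2 through the tether, because only the cis silaketal can close again. C1 and C6 come from osmylation anti to the O–Si–O bridge.

Key step: step 4

Assumption: the lipase is taken to follow the usual size rule for secondary alcohols with the Baylis–Hillman adduct (vinyl = medium group, acrylate unit = large group); the sense of the resolution is checked on the recovered alcohol before it is carried on.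

Step 1
Reactants: 1 acrolein; 2 methyl acrylate
Product: 3 racemic methyl 3-hydroxy-2-methylidenepent-4-enoate
Conditions: DABCO (0.15 equiv), methyl acrylate (3 equiv, also the solvent), slow addition of acrolein, 0 °C to rt
Reagents that add atoms: none
Why: Morita–Baylis–Hillman reaction, in which DABCO adds to the acrylate, the resulting enolate attacks the aldehyde carbon of acrolein and DABCO is expelled, so that C2 forms racemic and is resolved in step 2.

Step 2
Reactants: 3 racemic methyl 3-hydroxy-2-methylidenepent-4-enoate
Product: 4 methyl (3S)-3-hydroxy-2-methylidenepent-4-enoate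
Conditions: immobilised Burkholderia cepacia lipase, vinyl acetate, MTBE, 30 °C, stopped just past half conversion; chromatography
Reagents that add atoms: none
Why: Lipase-catalysed kinetic resolution by irreversible transesterification, where the size rule predicts fast acetylation of the (R)-alcohol, so the (S)-alcohol with the C2 configuration of the target stays behind and gains enantiopurity past half conversion.

Step 3
Reactants: 5 penta-1,4-dien-3-ol; 4 methyl (3S)-3-hydroxy-2-methylidenepent-4-enoate
Product: 7 mixed diisopropylsilaketal tetraene, via chlorosilane 6 (not isolated)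
Conditions: 5, iPr2SiCl2 (3 equiv), Et3N, CH2Cl2, 0 °C; excess silane stripped in vacuo; then 4, Et3N, DMAP (cat.), CH2Cl2, rt
Reagents that add atoms: diisopropyldichlorosilane, CC(C)[Si](Cl)(Cl)C(C)C
Why: Stepwise nucleophilic substitution at silicon (mixed silaketal formation), in which the two isopropyl groups slow the second substitution enough that the monochloride forms from the cheap achiral alcohol and is then capped by 4 with no change at C2.

Step 4
Reactants: 7 mixed diisopropylsilaketal tetraene
Product: 9 methyl (1R,5S)-3,3-di(propan-2-yl)-2,4-dioxa-3-silabicyclo[3.2.2]nona-6,8-diene-6-carboxylate, via cis-dioxasilepine triene 8 (not isolated)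
Conditions: second-generation Grubbs catalyst RuCl2(=CHPh)(H2IMes)(PCy3) (10 mol %, two portions), 1,4-benzoquinone (20 mol %), toluene (2 mM), 80 °C, argon sparge to carry off ethene
Reagents that add atoms: none
Why: Ring-closing olefin metathesis runs twice in one flask: the ruthenium alkylidene loads on a monosubstituted vinyl group and passes through metallacyclobutanes ([2+2]/retro-[2+2]), each cycle expelling ethene, so that C3=C4 and C1=C6 both arise from four =CH2 termini. The closest known reactions are the temporary-silicon-tethered ring-closing metathesis of mixed silaketals made from a chiral allylic alcohol and prochiral penta-1,4-dien-3-ol, the closure of 1,4,7-trienes to cyclohexa-1,4-dienes, the closure of Baylis–Hillman acrylates to cyclohexenecarboxylates, and transannular metathesis to bridged bicycles. The seven-membered 1,3-dioxa-2-silacyclohept-5-ene ring closes first by vinyl–vinyl metathesis (C3=C4, Z by ring size), and the six-membered carbocycle then closes transannularly across its 4,7-positions by vinyl–acrylate metathesis (C1=C6), giving a boat cyclohexa-1,4-diene spanned by O–Si–O, which the long Si–O bonds and the flat, flexible diene should accommodate. The one new stereocentre, C5, comes from the choice between the two diastereotopic vinyl groups of the divinylcarbinol half: C2 relays its configuration through the tether (both side chains pseudo-equatorial in the closing seven-membered ring favours cis), only cis-8 can close again, and the trans isomer can be reopened by the ruthenium methylidene and fed back. The step needs ring closure over chain growth (secured by the one-atom tether, the isopropyl groups on silicon, high dilution and ethene removal), engagement of the electron-poor 1,1-disubstituted alkene (secured by making it the intramolecular partner of a vinyl-derived alkylidene on an NHC catalyst), and survival of a bis-allylic diene (secured by the neutral medium, benzoquinone against ruthenium hydrides, and the bridge, which holds both bridgehead C–H bonds in the nodal planes of the alkenes and so blocks aromatisation).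

Step 5
Reactants: 9 bridged dienoate
Product: 10 [(1R,5S)-3,3-di(propan-2-yl)-2,4-dioxa-3-silabicyclo[3.2.2]nona-6,8-dien-6-yl]methanol
Conditions: iBu2AlH (2.5 equiv), CH2Cl2, −78 °C; cold aqueous potassium sodium tartrate work-up; used at once
Reagents that add atoms: none
Why: 1,2-Reduction of an α,β-unsaturated ester with iBu2AlH gives the allylic alcohol at low temperature without touching the hindered silaketal or the bridgehead stereocentres.

Step 6
Reactants: 10 bridged dienylmethanol
Product: 12 bridged triol (1-OH and 6-OH α; C7H2OH β; O-2 and O-5 joined by iPr2Si), via osmate ester 11 (not isolated)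
Conditions: OsO4 (1.05 equiv), TMEDA (1.1 equiv), CH2Cl2, −78 °C; then aq Na2SO3, THF, 40 °C
Reagents that add atoms: osmium tetroxide, O=[Os](=O)(=O)=O
Why: Hydrogen-bond-directed syn-dihydroxylation, in which the OsO4·TMEDA complex is held by the allylic C7–OH and so picks C1=C6 over C3=C4, and adds suprafacially from the face turned towards the C3=C4 bridge because the other face lies under the O–Si(iPr)2–O bridge, which sets C1 and C6 with both new OH groups cis to each other and anti to O-2 and O-5.

Step 7
Reactants: 12 bridged triol
Product: 13 fused triol with the iPr2Si group on O-2 and O-7 (1-OH, 5-OH and 6-OH free)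
Conditions: DBU (0.1 equiv), THF (dilute), 0 °C to rt, monitored and quenched with AcOH
Reagents that add atoms: none
Why: Base-catalysed intramolecular O-to-O silyl migration (alcohol exchange at silicon, as in the known isomerisation of cyclic silanediyl protecting groups), in which C7–OH lies on the bridge face next to silicon, attacks it and releases O-5, driven by exchange of a boat-locking seven-membered bridge for a six-membered 1,3-dioxa-2-silinane on a half-chair cyclohexene, with no C–O bond broken and hence no stereocentre touched.

Step 8
Reactants: 13 fused triol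
Product: 14 5,6-dibenzoate of 13
Conditions: BzCl (2.5 equiv), pyridine, DMAP (cat.), CH2Cl2, 0 °C to rt
Reagents that add atoms: benzoyl chloride, O=C(Cl)c1ccccc1
Why: Standard acylation (nucleophilic acyl substitution) of the two secondary alcohols, with the tertiary 1-OH too hindered to react under these conditions.

Step 9
Reactants: 14 silylene dibenzoate
Product: 15 (1R,2S,5R,6S)-5,6-dibenzoyloxy-1-(hydroxymethyl)cyclohex-3-ene-1,2-diol
Conditions: HF·pyridine, extra pyridine, THF, 0 °C
Reagents that add atoms: none
Why: Fluoride-driven cleavage of the silylene acetal in a buffered, weakly acidic medium frees O-2 and O-7 together and avoids base-induced acyl migration.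

Step 10
Reactants: 15 triol dibenzoate
Product: 16 target CNP0196993.1
Conditions: Ac2O (2.5 equiv), pyridine, DMAP (cat.), CH2Cl2, 0 °C to rt
Reagents that add atoms: acetic anhydride, CC(=O)OC(C)=O
Why: Standard acetylation of the primary C7–OH and the secondary 2-OH, with the tertiary 1-OH left free because it needs forcing conditions to acylate.

Compound list
1 | acrolein | C=CC=O | starting material
2 | methyl acrylate | C=CC(=O)OC | starting material
3 | racemic methyl 3-hydroxy-2-methylidenepent-4-enoate | C=CC(O)C(=C)C(=O)OC | intermediate
4 | methyl (3S)-3-hydroxy-2-methylidenepent-4-enoate | C=C[C@H](O)C(=C)C(=O)OC | intermediate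
5 | penta-1,4-dien-3-ol | C=CC(O)C=C | starting material
6 | chloro(penta-1,4-dien-3-yloxy)di(propan-2-yl)silane | C=CC(C=C)O[Si](Cl)(C(C)C)C(C)C | intermediate
7 | methyl (3S)-2-methylidene-3-{[(penta-1,4-dien-3-yloxy)di(propan-2-yl)silyl]oxy}pent-4-enoate | C=C[C@H](O[Si](OC(C=C)C=C)(C(C)C)C(C)C)C(=C)C(=O)OC | intermediate
8 | methyl 2-[(4S,7S)-7-ethenyl-2,2-di(propan-2-yl)-4,7-dihydro-1,3,2-dioxasilepin-4-yl]prop-2-enoate (cis) | COC(=O)C(=C)[C@@H]1C=C[C@H](C=C)O[Si](C(C)C)(C(C)C)O1 | intermediate
9 | methyl (1R,5S)-3,3-di(propan-2-yl)-2,4-dioxa-3-silabicyclo[3.2.2]nona-6,8-diene-6-carboxylate | COC(=O)C1=C[C@H]2C=C[C@@H]1O[Si](C(C)C)(C(C)C)O2 | intermediate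
10 | [(1R,5S)-3,3-di(propan-2-yl)-2,4-dioxa-3-silabicyclo[3.2.2]nona-6,8-dien-6-yl]methanol | OCC1=C[C@H]2C=C[C@@H]1O[Si](C(C)C)(C(C)C)O2 | intermediate
11 | TMEDA-bound cyclic osmate ester (hexavalent osmium) across O-1 and O-6 of 12 | OC[C@@]12[C@@H]3C=C[C@@H](O[Si](C(C)C)(C(C)C)O3)[C@@H]1O[Os-2]4(=O)(=O)(O2)[N+](C)(C)CC[N+]4(C)C | intermediate
12 | 6-(hydroxymethyl)-3,3-di(propan-2-yl)-2,4-dioxa-3-silabicyclo[3.2.2]non-8-ene-6,7-diol, both ring OH groups anti to the O–Si–O bridge | OC[C@@]1(O)[C@@H]2C=C[C@@H](O[Si](C(C)C)(C(C)C)O2)[C@@H]1O | intermediate
13 | cyclohexene triol with O-2 and O-7 in a cis-fused 2,2-di(propan-2-yl)-1,3-dioxa-2-silinane; 1-OH α, 5-OH β, 6-OH α | C1[C@@]2(O)[C@@H](O[Si](C(C)C)(C(C)C)O1)C=C[C@@H](O)[C@@H]2O | intermediate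
14 | 5,6-di-O-benzoyl derivative of 13 | C1[C@@]2(O)[C@@H](O[Si](C(C)C)(C(C)C)O1)C=C[C@@H](OC(=O)c1ccccc1)[C@@H]2OC(=O)c1ccccc1 | intermediate
15 | (1R,2S,5R,6S)-5,6-dibenzoyloxy-1-(hydroxymethyl)cyclohex-3-ene-1,2-diol (route numbering) | OC[C@@]1(O)[C@@H](O)C=C[C@@H](OC(=O)c2ccccc2)[C@@H]1OC(=O)c1ccccc1 | intermediate
16 | (1R,2S,5R,6S)-2-acetoxy-1-(acetoxymethyl)-5,6-dibenzoyloxycyclohex-3-en-1-ol (route numbering) | CC(=O)OC[C@@]1(O)[C@@H](OC(C)=O)C=C[C@@H](OC(=O)c2ccccc2)[C@@H]1OC(=O)c1ccccc1 | target

Total step count: 10. Longest linear sequence: 10 (steps 1–10; the second half, 5, is bought).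

Steps most likely to fail

Step 4. The cascade may stall after the first closure, because the cis ring must place both side chains pseudo-axial. The bridged diene may also be reopened by the catalyst, or chains may grow instead of rings. The fallback sets out from 7 and comes back at 9; it makes the two bonds in separate operations and puts the bridge on last.
- 7 is closed once with first-generation Grubbs catalyst RuCl2(=CHPh)(PCy3)2 in CH2Cl2 at reflux, which leaves the acrylate alone, and 8 is isolated.
- HF·pyridine in THF removes the tether and gives methyl (3S,4Z,6S)-3,6-dihydroxy-2-methylideneocta-4,7-dienoate F1.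
- This free 1,4,7-triene has no bridge to build. RuCl2(=CHPh)(H2IMes)(PCy3) in CH2Cl2 closes it to methyl (3R,6S)-3,6-dihydroxycyclohexa-1,4-diene-1-carboxylate F2, which is kept cold and neutral.
- iPr2Si(OTf)2 and 2,6-lutidine in CH2Cl2, −78 °C to 0 °C, then span the cis-1,4-diol and give 9.

Step 6. Osmylation may occur at C3=C4 or from the bridge face. It may also occur after a premature drift of the silylene in 10 onto O-7; any drift after the diol has formed is harmless, since step 7 converges it. The fallback sets out from 9 and comes back at 12; it oxidises before it reduces and relies on electronic control instead of hydrogen-bond control.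
- KMnO4 in acetone–water buffered with AcOH at −30 °C is a nucleophilic oxidant that attacks an enoate alkene faster than an isolated one. It should dihydroxylate C1=C6 from the open face and give methyl 6,7-dihydroxy-3,3-di(propan-2-yl)-2,4-dioxa-3-silabicyclo[3.2.2]non-8-ene-6-carboxylate F3.
- LiBH4 in THF at 0 °C reduces the α-hydroxy ester to 12.

Step 7. The migration may stop short, run on to O-6 (an O-6/O-7 six-membered silylene), or turn intermolecular. The fallback sets out from 12 and comes back at 16; it uses no migration and tells the hydroxyl groups apart by their own reactivity.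
- AcCl and 2,4,6-collidine in CH2Cl2 at −78 °C acetylate only the primary alcohol and give the bridged 7-O-acetyl diol F4.
- BzCl, pyridine and DMAP give the bridged 7-O-acetyl-6-O-benzoyl alcohol F5.
- HF·pyridine gives the 7-O-acetyl-6-O-benzoyl triol F6.
- BzCl (1 equiv) and pyridine in CH2Cl2 at −40 °C should acylate the pseudo-equatorial 5-OH ahead of the pseudo-axial 2-OH, which sits next to quaternary C1. This gives the 7-O-acetyl-5,6-di-O-benzoyl diol F7.
- Ac2O, pyridine and DMAP then give 16.

Further compounds
F1 | step 4 | methyl (3S,4Z,6S)-3,6-dihydroxy-2-methylideneocta-4,7-dienoate | COC(=O)C(=C)[C@@H](O)/C=C\[C@@H](O)C=C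
F2 | step 4 | methyl (3R,6S)-3,6-dihydroxycyclohexa-1,4-diene-1-carboxylate | COC(=O)C1=C[C@H](O)C=C[C@@H]1O
F3 | step 6 | methyl 6,7-dihydroxy-3,3-di(propan-2-yl)-2,4-dioxa-3-silabicyclo[3.2.2]non-8-ene-6-carboxylate, both OH anti to the bridge | COC(=O)[C@@]1(O)[C@@H]2C=C[C@@H](O[Si](C(C)C)(C(C)C)O2)[C@@H]1O
F4 | step 7 | bridged 7-O-acetyl diol | CC(=O)OC[C@@]1(O)[C@@H]2C=C[C@@H](O[Si](C(C)C)(C(C)C)O2)[C@@H]1O
F5 | step 7 | bridged 7-O-acetyl-6-O-benzoyl alcohol | CC(=O)OC[C@@]1(O)[C@@H]2C=C[C@@H](O[Si](C(C)C)(C(C)C)O2)[C@@H]1OC(=O)c1ccccc1
F6 | step 7 | 7-O-acetyl-6-O-benzoyl triol | CC(=O)OC[C@@]1(O)[C@@H](O)C=C[C@@H](O)[C@@H]1OC(=O)c1ccccc1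
F7 | step 7 | 7-O-acetyl-5,6-di-O-benzoyl diol | CC(=O)OC[C@@]1(O)[C@@H](O)C=C[C@@H](OC(=O)c2ccccc2)[C@@H]1OC(=O)c1ccccc1
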